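## Retrosynthetic overview

1. The target is reached by fluoride removal of two silyl ethers from a bis-silylated (3S)-isoflavanone, which comes from oxidation of a cis-(3S,4S)-isoflavan-4-ol.
2. That alcohol comes from the isoflavone by asymmetric transfer hydrogenation with dynamic kinetic resolution, which sets C3.
3. The isoflavone is cut at the C3–aryl bond into a 3-iodochromone (rings A and C) and a chromenyl pinacol boronate (ring B plus the dimethylpyran ring D), joined by Suzuki–Miyaura coupling.
4. The iodochromone is built from resorcinol: Ir C–H borylation/oxidation gives the third oxygen, directed ortho-metalation/acylation the ketone, enaminone iodocyclisation ring C.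
5. The boronate is built from catechol: para-bromination, propargyl ether Claisen cascade (ring D), borylation. Ring order: A, then C; B, then D; the stereocentre last.

Assumption: the target is the (3S) enantiomer encoded by the SMILES; compounds that deliver skeletal carbon are numbered as reactants, other atom donors stand on the reagent line.

## Route

**Step 1**
Reactants: 1 resorcinol
Product: 2 3-methoxyphenol
Conditions: MeI (1.0 equiv), K2CO3 (1.0 equiv), resorcinol in excess (2 equiv), acetone, reflux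
Reagents that add atoms: iodomethane, CI
Why: Williamson O-methylation with limiting MeI stops mainly at the monoether of the symmetric diol, and unreacted resorcinol is washed out with water.

**Step 2**
Reactants: 2 3-methoxyphenol
Product: 3 1-methoxy-3-(methoxymethoxy)benzene
Conditions: MOMCl, i-Pr2NEt, CH2Cl2, 0 °C → rt
Reagents that add atoms: chloromethyl methyl ether, COCCl
Why: Acetal (MOM) protection of the phenol, which also installs the strong ortho-directing group used in step 5.

**Step 3**
Reactants: 3 1-methoxy-3-(methoxymethoxy)benzene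
Product: 5 3-methoxy-5-(methoxymethoxy)phenol, via arylboronate 4 (not isolated)
Conditions: B2pin2 (0.55 equiv), [Ir(OMe)(cod)]2 (1.5 mol %), 4,4'-di-tert-butyl-2,2'-bipyridine (3 mol %), THF, 80 °C; then 30 % H2O2, aq NaOH, 0 °C → rt
Reagents that add atoms: bis(pinacolato)diboron, CC1(C)OB(OC1(C)C)B1OC(C)(C)C(C)(C)O1 (boryl group of 4); hydrogen peroxide, OO (phenol oxygen of 5)
Why: Sterically controlled Ir-catalysed C–H borylation goes to C5, the only position without an ortho substituent, and oxidation of the C–B bond gives the phenol.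

**Step 4**
Reactants: 5 3-methoxy-5-(methoxymethoxy)phenol
Product: 6 triisopropyl[3-methoxy-5-(methoxymethoxy)phenoxy]silane
Conditions: i-Pr3SiCl, imidazole, DMF, rt
Reagents that add atoms: chlorotriisopropylsilane, CC(C)[Si](Cl)(C(C)C)C(C)C
Why: Silylation gives a bulky, non-directing aryl silyl ether that protects the future 7-OH and shields both flanking ring positions from lithiation.

**Step 5**
Reactants: 6 triisopropyl[3-methoxy-5-(methoxymethoxy)phenoxy]silane; 7 N-methoxy-N-methylacetamide
Product: 10 1-[2-methoxy-6-(methoxymethoxy)-4-(triisopropylsilyloxy)phenyl]ethan-1-one, via aryllithium 8 (not isolated), via lithium hemiaminal 9 (not isolated)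
Conditions: n-BuLi, TMEDA, THF, −20 → 0 °C; then 7, −78 → 0 °C; aq NH4Cl
Reagents that add atoms: n-butyllithium, [Li]CCCC (lithium of 8 and 9)
Why: Directed ortho-metalation occurs at the carbon between OMe and OMOM (cooperative coordination, silyloxy-flanked sites blocked), and Weinreb amide acylation stops at the ketone because the chelated tetrahedral adduct survives until work-up.

**Step 6**
Reactants: 10 1-[2-methoxy-6-(methoxymethoxy)-4-(triisopropylsilyloxy)phenyl]ethan-1-one
Product: 11 1-[2-hydroxy-6-methoxy-4-(triisopropylsilyloxy)phenyl]ethan-1-one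
Conditions: HCl (2 M in MeOH), rt
Reagents that add atoms: none
Why: Acid-catalysed acetal methanolysis removes the MOM group ortho to the carbonyl (assisted by hydrogen bonding to the ketone), while the aryl triisopropylsilyl ether is stable to dilute acid.

**Step 7**
Reactants: 11 1-[2-hydroxy-6-methoxy-4-(triisopropylsilyloxy)phenyl]ethan-1-one; 12 N,N-dimethylformamide dimethyl acetal
Product: 14 3-iodo-5-methoxy-7-(triisopropylsilyloxy)-4H-chromen-4-one, via enaminone 13 (not isolated)
Conditions: 12 (neat), 95 °C; evaporate; then I2, CHCl3, rt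
Reagents that add atoms: iodine, II
Why: Enaminone condensation followed by iodine-induced cyclisation (Gammill 3-iodochromone synthesis): the α-iodo iminium is closed by the hydrogen-bonded phenol with loss of dimethylamine.

**Step 8**
Reactants: 15 catechol
Product: 16 2-(methoxymethoxy)phenol
Conditions: MOMCl (1.0 equiv), i-Pr2NEt, CH2Cl2, 0 °C
Reagents that add atoms: chloromethyl methyl ether, COCCl
Why: Mono-acetalisation of a symmetric diol with one equivalent of electrophile; the MOM group cannot migrate between the catechol oxygens under the basic conditions of step 10.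

**Step 9**
Reactants: 16 2-(methoxymethoxy)phenol
Product: 17 4-bromo-2-(methoxymethoxy)phenol
Conditions: NBS, MeCN, −10 → 0 °C
Reagents that add atoms: N-bromosuccinimide, O=C1CCC(=O)N1Br
Why: Electrophilic aromatic bromination goes para to the free hydroxyl, the stronger donor, which places bromine para to the future pyran oxygen.

**Step 10**
Reactants: 17 4-bromo-2-(methoxymethoxy)phenol; 18 3-chloro-3-methylbut-1-yne
Product: 19 4-bromo-2-(methoxymethoxy)-1-[(2-methylbut-3-yn-2-yl)oxy]benzene
Conditions: CuCl2·2H2O (0.5 mol %), DBU, MeCN, 0 °C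
Reagents that add atoms: none
Why: Copper-catalysed propargylic substitution (Godfrey O-alkylation) makes the tertiary aryl propargyl ether, which plain SN2 chemistry cannot.

**Step 11**
Reactants: 19 4-bromo-2-(methoxymethoxy)-1-[(2-methylbut-3-yn-2-yl)oxy]benzene
Product: 21 6-bromo-8-(methoxymethoxy)-2,2-dimethyl-2H-chromene, via allenylphenol 20 (not isolated)
Conditions: PhNEt2, 180 °C
Reagents that add atoms: none
Why: Aromatic propargyl Claisen rearrangement into the only free ortho position, then 1,5-hydrogen shift and oxa-6π electrocyclisation, closes the 2,2-dimethylpyran ring.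

**Step 12**
Reactants: 21 6-bromo-8-(methoxymethoxy)-2,2-dimethyl-2H-chromene
Product: 22 6-bromo-2,2-dimethyl-2H-chromen-8-ol
Conditions: HCl (2 M in MeOH), 40 °C
Reagents that add atoms: none
Why: Acid-catalysed acetal methanolysis frees the phenol; the bromine-deactivated chromene double bond tolerates dilute methanolic acid.

**Step 13**
Reactants: 22 6-bromo-2,2-dimethyl-2H-chromen-8-ol
Product: 23 [(6-bromo-2,2-dimethyl-2H-chromen-8-yl)oxy]triisopropylsilane
Conditions: i-Pr3SiCl, imidazole, DMF, 40 °C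
Reagents that add atoms: chlorotriisopropylsilane, CC(C)[Si](Cl)(C(C)C)C(C)C
Why: Silylation puts the same fluoride-labile group on both phenols, so the last step can be one non-basic deprotection.

**Step 14**
Reactants: 23 [(6-bromo-2,2-dimethyl-2H-chromen-8-yl)oxy]triisopropylsilane
Product: 24 triisopropyl{[2,2-dimethyl-6-(4,4,5,5-tetramethyl-1,3,2-dioxaborolan-2-yl)-2H-chromen-8-yl]oxy}silane
Conditions: B2pin2, PdCl2(dppf) (3 mol %), KOAc, 1,4-dioxane, 90 °C
Reagents that add atoms: bis(pinacolato)diboron, CC1(C)OB(OC1(C)C)B1OC(C)(C)C(C)(C)O1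
Why: Miyaura borylation converts the aryl bromide into the pinacol boronate without touching the chromene alkene or the silyl ether.

**Step 15**
Reactants: 14 3-iodo-5-methoxy-7-(triisopropylsilyloxy)-4H-chromen-4-one; 24 triisopropyl{[2,2-dimethyl-6-(4,4,5,5-tetramethyl-1,3,2-dioxaborolan-2-yl)-2H-chromen-8-yl]oxy}silane
Product: 25 3-[2,2-dimethyl-8-(triisopropylsilyloxy)-2H-chromen-6-yl]-5-methoxy-7-(triisopropylsilyloxy)-4H-chromen-4-one
Conditions: PdCl2(dppf) (5 mol %), K3PO4, 1,4-dioxane/H2O (9:1), 60 °C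
Reagents that add atoms: none
Why: Suzuki–Miyaura cross-coupling; oxidative addition into the electron-poor C3–I bond is fast, and mild phosphate base at 60 °C spares the pyranone and both aryl silyl ethers.

**Step 16**
Reactants: 25 3-[2,2-dimethyl-8-(triisopropylsilyloxy)-2H-chromen-6-yl]-5-methoxy-7-(triisopropylsilyloxy)-4H-chromen-4-one
Product: 27 (3S,4S)-3-[2,2-dimethyl-8-(triisopropylsilyloxy)-2H-chromen-6-yl]-5-methoxy-7-(triisopropylsilyloxy)chroman-4-ol, via racemic isoflavanone 26 (not isolated)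
Conditions: RuCl[(S,S)-TsDPEN](p-cymene) (5 mol %), HCO2H/Et3N (1:1), EtOAc, 45 °C
Reagents that add atoms: none
Why: Noyori–Ikariya asymmetric transfer hydrogenation: conjugate reduction gives the isoflavanone, which racemises at C3 through its enol under Et3N while the (S,S)-catalyst reduces only the enantiomer leading to the cis alcohol, setting C4 as S (as chroman-4-one gives the (S)-alcohol) and C3 as S by dynamic kinetic resolution.

**Step 17**
Reactants: 27 (3S,4S)-3-[2,2-dimethyl-8-(triisopropylsilyloxy)-2H-chromen-6-yl]-5-methoxy-7-(triisopropylsilyloxy)chroman-4-ol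
Product: 28 (3S)-3-[2,2-dimethyl-8-(triisopropylsilyloxy)-2H-chromen-6-yl]-5-methoxy-7-(triisopropylsilyloxy)chroman-4-one
Conditions: Dess–Martin periodinane, NaHCO3, CH2Cl2, 0 °C → rt
Reagents that add atoms: none
Why: Dess–Martin oxidation of the benzylic alcohol under buffered, non-enolising conditions removes the C4 centre and leaves the C3 centre (S, same substituent priorities as in the alcohol) untouched.

**Step 18**
Reactants: 28 (3S)-3-[2,2-dimethyl-8-(triisopropylsilyloxy)-2H-chromen-6-yl]-5-methoxy-7-(triisopropylsilyloxy)chroman-4-one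
Product: 29 (3S)-7-hydroxy-3-(8-hydroxy-2,2-dimethyl-2H-chromen-6-yl)-5-methoxychroman-4-one
Conditions: Bu4NF/AcOH (1:1, 2.5 equiv), THF, 0 °C
Reagents that add atoms: none
Why: Fluoride-driven desilylation buffered with acetic acid protonates the phenoxides at once, so the base-labile C3 centre, the aryl methyl ether and the chromene are not affected.

## Compound list

1 | resorcinol (benzene-1,3-diol) | Oc1cccc(O)c1 | starting material
2 | 3-methoxyphenol | COc1cccc(O)c1 | intermediate
3 | 1-methoxy-3-(methoxymethoxy)benzene | COCOc1cccc(OC)c1 | intermediate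
4 | 2-[3-methoxy-5-(methoxymethoxy)phenyl]-4,4,5,5-tetramethyl-1,3,2-dioxaborolane | COCOc1cc(OC)cc(B2OC(C)(C)C(C)(C)O2)c1 | intermediate
5 | 3-methoxy-5-(methoxymethoxy)phenol | COCOc1cc(O)cc(OC)c1 | intermediate
6 | triisopropyl[3-methoxy-5-(methoxymethoxy)phenoxy]silane | COCOc1cc(OC)cc(O[Si](C(C)C)(C(C)C)C(C)C)c1 | intermediate
7 | N-methoxy-N-methylacetamide | CC(=O)N(C)OC | starting material
8 | [2-methoxy-6-(methoxymethoxy)-4-(triisopropylsilyloxy)phenyl]lithium | [Li]c1c(OC)cc(O[Si](C(C)C)(C(C)C)C(C)C)cc1OCOC | intermediate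
9 | lithium 1-[methoxy(methyl)amino]-1-[2-methoxy-6-(methoxymethoxy)-4-(triisopropylsilyloxy)phenyl]ethan-1-olate (racemic) | CC(O[Li])(N(C)OC)c1c(OC)cc(O[Si](C(C)C)(C(C)C)C(C)C)cc1OCOC | intermediate
10 | 1-[2-methoxy-6-(methoxymethoxy)-4-(triisopropylsilyloxy)phenyl]ethan-1-one | CC(=O)c1c(OC)cc(O[Si](C(C)C)(C(C)C)C(C)C)cc1OCOC | intermediate
11 | 1-[2-hydroxy-6-methoxy-4-(triisopropylsilyloxy)phenyl]ethan-1-one | CC(=O)c1c(O)cc(O[Si](C(C)C)(C(C)C)C(C)C)cc1OC | intermediate
12 | N,N-dimethylformamide dimethyl acetal (1,1-dimethoxy-N,N-dimethylmethanamine) | COC(OC)N(C)C | starting material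
13 | (E)-3-(dimethylamino)-1-[2-hydroxy-6-methoxy-4-(triisopropylsilyloxy)phenyl]prop-2-en-1-one | CN(C)/C=C/C(=O)c1c(O)cc(O[Si](C(C)C)(C(C)C)C(C)C)cc1OC | intermediate
14 | 3-iodo-5-methoxy-7-(triisopropylsilyloxy)-4H-chromen-4-one | COc1cc(O[Si](C(C)C)(C(C)C)C(C)C)cc2occ(I)c(=O)c12 | intermediate
15 | catechol (benzene-1,2-diol) | Oc1ccccc1O | starting material
16 | 2-(methoxymethoxy)phenol | COCOc1ccccc1O | intermediate
17 | 4-bromo-2-(methoxymethoxy)phenol | COCOc1cc(Br)ccc1O | intermediate
18 | 3-chloro-3-methylbut-1-yne | CC(C)(Cl)C#C | starting material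
19 | 4-bromo-2-(methoxymethoxy)-1-[(2-methylbut-3-yn-2-yl)oxy]benzene | COCOc1cc(Br)ccc1OC(C)(C)C#C | intermediate
20 | 4-bromo-2-(methoxymethoxy)-6-(3-methylbuta-1,2-dien-1-yl)phenol | COCOc1cc(Br)cc(C=C=C(C)C)c1O | intermediate
21 | 6-bromo-8-(methoxymethoxy)-2,2-dimethyl-2H-chromene | COCOc1cc(Br)cc2C=CC(C)(C)Oc12 | intermediate
22 | 6-bromo-2,2-dimethyl-2H-chromen-8-ol | Oc1cc(Br)cc2C=CC(C)(C)Oc12 | intermediate
23 | [(6-bromo-2,2-dimethyl-2H-chromen-8-yl)oxy]triisopropylsilane | CC(C)[Si](Oc1cc(Br)cc2C=CC(C)(C)Oc12)(C(C)C)C(C)C | intermediate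
24 | triisopropyl{[2,2-dimethyl-6-(4,4,5,5-tetramethyl-1,3,2-dioxaborolan-2-yl)-2H-chromen-8-yl]oxy}silane | CC(C)[Si](Oc1cc(B3OC(C)(C)C(C)(C)O3)cc2C=CC(C)(C)Oc12)(C(C)C)C(C)C | intermediate
25 | 3-[2,2-dimethyl-8-(triisopropylsilyloxy)-2H-chromen-6-yl]-5-methoxy-7-(triisopropylsilyloxy)-4H-chromen-4-one | COc1cc(O[Si](C(C)C)(C(C)C)C(C)C)cc2occ(-c3cc(O[Si](C(C)C)(C(C)C)C(C)C)c4OC(C)(C)C=Cc4c3)c(=O)c12 | intermediate
26 | racemic 3-[2,2-dimethyl-8-(triisopropylsilyloxy)-2H-chromen-6-yl]-5-methoxy-7-(triisopropylsilyloxy)chroman-4-one | COc1cc(O[Si](C(C)C)(C(C)C)C(C)C)cc2OCC(c3cc(O[Si](C(C)C)(C(C)C)C(C)C)c4OC(C)(C)C=Cc4c3)C(=O)c12 | intermediate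
27 | (3S,4S)-3-[2,2-dimethyl-8-(triisopropylsilyloxy)-2H-chromen-6-yl]-5-methoxy-7-(triisopropylsilyloxy)chroman-4-ol (3,4-cis) | COc1cc(O[Si](C(C)C)(C(C)C)C(C)C)cc2c1[C@@H](O)[C@@H](c1cc(O[Si](C(C)C)(C(C)C)C(C)C)c3c(c1)C=CC(C)(C)O3)CO2 | intermediate
28 | (3S)-3-[2,2-dimethyl-8-(triisopropylsilyloxy)-2H-chromen-6-yl]-5-methoxy-7-(triisopropylsilyloxy)chroman-4-one | COc1cc(O[Si](C(C)C)(C(C)C)C(C)C)cc2c1C(=O)[C@@H](c1cc(O[Si](C(C)C)(C(C)C)C(C)C)c3c(c1)C=CC(C)(C)O3)CO2 | intermediate
29 | (3S)-7-hydroxy-3-(8-hydroxy-2,2-dimethyl-2H-chromen-6-yl)-5-methoxychroman-4-one | COc1cc(O)cc2c1C(=O)[C@@H](c1cc(O)c3c(c1)C=CC(C)(C)O3)CO2 | target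

## Step count and risks

Total step count: 18. Longest linear sequence: 11 steps (steps 1–7 then 15–18; the other branch, steps 8–14 then 15–18, is equally long).

**Step 16 is the most likely to fail.** The peri-methoxy group and the bulky silyl ethers may slow the conjugate reduction or the ketone reduction, and cis-selectivity or ee may erode. The fallback sets out from 25 and comes back at 28, bypassing 27 and step 17. Conjugate reduction of 25 with LiBH(s-Bu)3 in THF at −78 °C and trapping of the enolate with Me3SiCl gives the silyl enol ether 3-[2,2-dimethyl-8-(triisopropylsilyloxy)-2H-chromen-6-yl]-5-methoxy-7-(triisopropylsilyloxy)-4-(trimethylsilyloxy)-2H-chromene F1. F1 is then protonated enantioselectively with a BINOL-derived N-triflyl thiophosphoramide (5 mol %) and phenol as the stoichiometric proton source in toluene. The catalyst antipode that gives the (S)-ketone 28 is chosen on an analytical run.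

**Step 15 is the second risk.** The 7-silyloxychromone is sensitive to aqueous base (desilylation, pyranone opening) and the electron-rich boronate can protodeboronate. The fallback sets out from ketone 10 and bromide 23 and comes back at 25, forming the aryl–C3 bond before ring C exists. Palladium-catalysed ketone α-arylation (Pd2(dba)3, Xantphos, K3PO4, toluene, 80 °C) gives the deoxybenzoin 2-[2,2-dimethyl-8-(triisopropylsilyloxy)-2H-chromen-6-yl]-1-[2-methoxy-6-(methoxymethoxy)-4-(triisopropylsilyloxy)phenyl]ethan-1-one F2. Methanolic HCl removes the ortho MOM group to give 2-[2,2-dimethyl-8-(triisopropylsilyloxy)-2H-chromen-6-yl]-1-[2-hydroxy-6-methoxy-4-(triisopropylsilyloxy)phenyl]ethan-1-one F3. Heating F3 with 12 in toluene at 90 °C adds C2 and cyclises to isoflavone 25.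

**Step 5 is the third risk.** The hindered aryllithium may deprotonate the Weinreb acetamide instead of adding to it. The fallback sets out from 6 and comes back at 10. The same lithiation gives 8, which is trapped at −78 °C with acetaldehyde, a far better electrophile, to give racemic 1-[2-methoxy-6-(methoxymethoxy)-4-(triisopropylsilyloxy)phenyl]ethan-1-ol F4. Dess–Martin oxidation of F4 (CH2Cl2, NaHCO3, rt) then gives ketone 10.

## Further compounds

F1 | step 16 | 3-[2,2-dimethyl-8-(triisopropylsilyloxy)-2H-chromen-6-yl]-5-methoxy-7-(triisopropylsilyloxy)-4-(trimethylsilyloxy)-2H-chromene | COc1cc(O[Si](C(C)C)(C(C)C)C(C)C)cc2OCC(c3cc(O[Si](C(C)C)(C(C)C)C(C)C)c4OC(C)(C)C=Cc4c3)=C(O[Si](C)(C)C)c12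
F2 | step 15 | 2-[2,2-dimethyl-8-(triisopropylsilyloxy)-2H-chromen-6-yl]-1-[2-methoxy-6-(methoxymethoxy)-4-(triisopropylsilyloxy)phenyl]ethan-1-one | COCOc1cc(O[Si](C(C)C)(C(C)C)C(C)C)cc(OC)c1C(=O)Cc1cc(O[Si](C(C)C)(C(C)C)C(C)C)c2OC(C)(C)C=Cc2c1
F3 | step 15 | 2-[2,2-dimethyl-8-(triisopropylsilyloxy)-2H-chromen-6-yl]-1-[2-hydroxy-6-methoxy-4-(triisopropylsilyloxy)phenyl]ethan-1-one | COc1cc(O[Si](C(C)C)(C(C)C)C(C)C)cc(O)c1C(=O)Cc1cc(O[Si](C(C)C)(C(C)C)C(C)C)c2OC(C)(C)C=Cc2c1
F4 | step 5 | 1-[2-methoxy-6-(methoxymethoxy)-4-(triisopropylsilyloxy)phenyl]ethan-1-ol (racemic) | CC(O)c1c(OC)cc(O[Si](C(C)C)(C(C)C)C(C)C)cc1OCOC
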